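## Structural features

25 is a 3,5,7-trihydroxyflavone (ring A = C4a to C8a, pyranone ring C with O1, phenyl ring B on C2). Its C8 is bonded to C5 of a 1-phenyl-7-(4-hydroxy-3-methoxyphenyl)heptan-3-one chain, with C1 at the phenyl, C3 the ketone and C7 at the guaiacyl ring. C5 is the only stereocentre, (R): a tertiary benzylic C–H between the C4 methylene (α to the ketone) and the C6 methylene, with no neighbouring stereocentre to relay from. The fragile parts are the free phloroglucinol-type ring A and the 3-hydroxy-4-pyranone (oxidised in base and air), the aryl methyl ether that must outlive every deprotection, and the C3 ketone, which is enolisable on both sides and sits 1,5 to the 7-hydroxyl (reversible hemiketal closure). C5 is β to the ketone and attached to an electron-rich arene, so hot strong acid could erode it by retro-Michael cleavage, although it cannot epimerise by simple enolisation. The real difficulty is twofold: a stereocentre whose two methylene arms differ only two atoms away, and the regiochemistry of ring A, where the oxygen next to the chain-bearing carbon must become O1 so that the chain ends at C8 and not C6. The key step uses the fact that the outer carbons of both arms (C3 and C7) can be carboxyl carbons, which makes C5 the prochiral carbon of a 3-arylglutaric anhydride. An aryl nucleophile that distinguishes the two enantiotopic carbonyl groups makes the C7–guaiacyl bond and the stereocentre together, and the surviving carboxyl (C3) later lactonises onto one ortho oxygen of ring A, which settles the O1 question.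

## Logic of the disconnections

25 ⇒ 23 (through 24). The three O–benzyl bonds and the two ketal C–O bonds are restored. The free polyphenol, the 7-hydroxyl and the C3 ketone cannot pass through the base and peroxide steps, so they appear last. The forward step needs dilute acid and then hydrogenolysis that leave the C2=C3 bond, the ketone and the methyl ether alone.

23 ⇒ 22. The O1–C2 bond and the C3–OH bond of ring C are cut, which removes a whole ring and leaves an enone. The forward oxidative cyclisation is regiochemically fixed only if a single phenol flanks the enone carbonyl, and that phenol must sit on the carbon next to the chain-bearing carbon.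

22 ⇒ 20 + 21. The enone C=C bond (future C2–C3) is cut by a retro-aldol condensation. This takes ring B off as 21. The forward step demands that the chain ketone is not enolisable under KOH, hence the dioxolane in 20.

20 ⇒ 19. Only the ketal is removed. The forward step must choose the dialkyl ketone over the hydrogen-bonded aryl ketone.

19 ⇒ 17 (through 18). The aryl–acetyl bond (future C4a–C4) is cut and the acetyl group is returned to the neighbouring oxygen. Delivering the acyl group from the one free phenol is what fixes its position. The forward rearrangement must go ortho and must spare the benzyl ethers. It is placed before ketalisation because a dioxolane would not survive the Lewis acid.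

17 ⇒ 15 + 16. Chain bond C2–C3 is cut, leaving an N-methoxy-N-methyl amide at C3 and a two-carbon Grignard unit. The forward step must stop at the ketone.

15 ⇒ 14. The amide C–N bond is cut and C3 is tied back to the ring oxygen as a lactone. In 14 this lactone is the only ring A oxygen without a benzyl group, so opening it frees exactly the oxygen that becomes O1.

14 ⇒ 13. Three O–benzyl bonds are cut. The forward alkylation must not open the aryl lactone.

13 ⇒ 11 (through 12). The lactone C–O bond is cut, the C7 carbonyl oxygen is put back and four benzyl groups are returned. One hydrogenation does all of this in the forward sense. Because the two ortho oxygens of the symmetric ring are equivalent, lactonisation gives one product.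

11 ⇒ 7 + 10 (key step). The C7–aryl bond is cut. This turns a chiral keto acid into an achiral anhydride and a simple aryl Grignard reagent, the largest gain in simplicity in the plan. The forward step must distinguish two enantiotopic carbonyl groups and stop after one addition. The benzyl ethers of 7 are kept on purpose: they survive hot alkali and the Grignard reagent, their bulk should help the discrimination, and they leave in the same operation that deoxygenates C7.

10 ⇒ 9 ⇒ 8. The C–Mg bond and one O–benzyl bond are cut, leading to a commercial bromophenol.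

7 ⇒ 6 ⇒ 5 ⇒ 2 + 3, and 2 ⇒ 1. The anhydride C–O bond, then the two acetyl C–C bonds, then the two C–C bonds from the benzylic carbon to the acetoacetate carbons are cut. The forward condensation must work on a hindered, electron-rich aldehyde.

## Other disconnections considered

Alternative 1: Three bonds of ring A are cut (C8–C8a, C6–C7 and C4a–C8a), so the ring is assembled around a stereocentre that already exists.
- Forward key step: 3-ethoxycyclobut-2-en-1-one A3 is heated with the chiral siloxyalkyne triisopropyl{[(3R)-5-[4-(benzyloxy)-3-methoxyphenyl]-3-{[2-(2-phenylethyl)-1,3-dioxolan-2-yl]methyl}pent-1-yn-1-yl]oxy}silane A2. Ring opening to a vinylketene, [2+2] addition to the ynol ether, a second four-electron opening and a six-electron closure would give the phenol 2-{(2R)-4-[4-(benzyloxy)-3-methoxyphenyl]-1-[2-(2-phenylethyl)-1,3-dioxolan-2-yl]butan-2-yl}-5-ethoxy-3-[(triisopropylsilyl)oxy]phenol A1.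
- In its favour: A1 carries three chemically different oxygens placed by the mechanism itself. This is better than the chosen plan, which needs the lactone detour of steps 7 to 9. The stereocentre is not touched.
- Against it: the stereochemical problem is only moved, since A2 contains the same kind of centre with two similar methylene arms and must be made enantiopure first. The α-branched ynol ether is a hindered partner for the ketene. The ethyl ether must later be cleaved beside an aryl methyl ether.
- Comparison: the acetyl group would still have to be introduced ortho to the free phenol of A1, so on that point it is only the equal of step 11. Structurally both plans reach an ortho-hydroxyaryl ketone. Mechanistically it is a thermal pericyclic cascade without reagent control, against a ligand-controlled addition. In step economy the ring synthesis is one step, but A2 should cost about as many steps as 7 and 11 together, so no saving is expected.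

Alternative 2: The chain bond C4–C5 is cut on the complete, protected flavonol.
- Forward key step: the allylic β-keto ester (1R,2E)-1-[4-(benzyloxy)-3-methoxyphenyl]-3-[3,5,7-tris(benzyloxy)-4-oxo-2-phenyl-4H-chromen-8-yl]prop-2-en-1-yl 3-oxo-5-phenylpentanoate A5 is enolised. A [3,3] shift through a chair would place C4 on the alkene terminus that bears flavonol C8, and loss of CO2 would give the ketone 3,5,7-tris(benzyloxy)-8-[(1E,3S)-1-[4-(benzyloxy)-3-methoxyphenyl]-5-oxo-7-phenylhept-1-en-3-yl]-2-phenyl-4H-chromen-4-one A4. The (R) carbinol is the one required for a chair with the guaiacyl group equatorial.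
- In its favour: one hydrogenation would finish the synthesis after the key step, which is better than the nine steps that follow step 6 here. The ketone appears unmasked, so no ketal is needed (also better). Chirality is relayed within the molecule, so no stoichiometric chiral ligand is used.
- Against it: the carbinol of A5 is benzylic to an alkoxyarene and allylic to an alkene conjugated with an electron-rich chromone, so ionisation, 1,3-transposition and racemisation would compete with acylation and with the rearrangement. The new bond forms next to the doubly ortho-substituted C8, which crowds the chair and could open the boat pathway. An 8-alkenyl flavonol must be made regioselectively.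
- Comparison: structurally the same three carbons are placed around C5, but the flavonol has to survive enolate chemistry. Mechanistically the fidelity rests on a labile stereocentre, against reagent control on a robust achiral anhydride. Step economy is better after the key step and probably equal overall once the asymmetric synthesis of the carbinol and the C8 alkenylation are counted.

Alternative 3: Ring A bond C4a–C5 is cut, which traces the acylphloroglucinol to a polyketide-like pyranone.
- Forward key step: Mg(OMe)2 in methanol opens 4-hydroxy-5-{(2R)-4-[4-(benzyloxy)-3-methoxyphenyl]-1-[2-(2-phenylethyl)-1,3-dioxolan-2-yl]butan-2-yl}-6-(2-oxopropyl)-2H-pyran-2-one A7 to a chelated triketo ester. Its C4a carbanion attacks the ester carbon (6-exo-trig Claisen condensation), and aromatisation would give 1-{2,4,6-trihydroxy-3-[(2R)-4-[4-(benzyloxy)-3-methoxyphenyl]-1-[2-(2-phenylethyl)-1,3-dioxolan-2-yl]butan-2-yl]phenyl}ethan-1-one A6.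
- In its favour: the acetyl group is in place by construction, with no ortho-versus-para question. This is better than step 11. The aromatisation is strongly downhill, so the ring-forming event is at least the equal of the chosen key step in reliability. Ring A needs no protecting group while it is built.
- Against it: A6 has three free hydroxyls, two of which flank the acetyl group, so the later pyranone closure could give the 6- or the 8-substituted flavonol unless two hydroxyls are protected selectively on steric grounds alone. Here the chosen plan, which holds the O1 oxygen as a lactone, is better. The stereocentre is again imported and sits next to the most acidic carbon of a β-diketone array. A 5-sec-alkyl-4-hydroxypyranone such as A7 has no short synthesis.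
- Comparison: structurally it reaches the stage that the chosen plan reaches as 19, but without differentiated oxygens. Mechanistically it is a condensation with no stereochemical role, against a stereo-defining addition. In step economy it has fewer operations on ring A and more on the chain, and is probably longer overall.

Key step: step 6

Assumption: step 6 is written for the sparteine enantiomer that gives the (R) acid 11; the sense would be checked on the first batch, and both enantiomers of the ligand are commercial.

Consistency check: the acid arm of 11 becomes C4–C3 and the keto arm becomes C6–C7; the CIP order aryl > C3-side arm > C7-side arm holds from 11 to 25, so the descriptor stays (R) throughout.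

## Route

Step 1
Reactants: 1 2,4,6-trihydroxybenzaldehyde
Product: 2 2,4,6-tris(benzyloxy)benzaldehyde
Conditions: BnBr (3.3 equiv), K2CO3, DMF, 60 °C
Reagents that add atoms: benzyl bromide, BrCc1ccccc1
Why: Williamson etherification; the formyl group lowers ring nucleophilicity, so O-alkylation should prevail over C-benzylation, and warming completes alkylation of the two chelated ortho hydroxyls.

Step 2
Reactants: 2 2,4,6-tris(benzyloxy)benzaldehyde; 3 ethyl acetoacetate (2.2 equiv)
Product: 5 diethyl 2,4-diacetyl-3-[2,4,6-tris(benzyloxy)phenyl]pentanedioate, via arylidene acetoacetate 4 (not isolated)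
Conditions: piperidine (0.2 equiv), EtOH, 25–40 °C, 3–5 d
Reagents that add atoms: none
Why: Knoevenagel condensation followed by Michael addition of a second acetoacetate to the arylidene; the bis-adduct should crystallise as a diastereomer mixture (in part as its internal aldol form), all of which converges in step 3.

Step 3
Reactants: 5 diethyl 2,4-diacetyl-3-[2,4,6-tris(benzyloxy)phenyl]pentanedioate
Product: 6 3-[2,4,6-tris(benzyloxy)phenyl]pentanedioic acid
Conditions: NaOH (50 % aq), EtOH, reflux; then HCl to pH 1
Reagents that add atoms: NaOH (sodium hydroxide), [Na+].[OH-]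
Why: Retro-Claisen (acid) cleavage of both acetyl groups by concentrated alkali together with ester saponification; aryl benzyl ethers are inert to hot base and the product is achiral.

Step 4
Reactants: 6 3-[2,4,6-tris(benzyloxy)phenyl]pentanedioic acid
Product: 7 4-[2,4,6-tris(benzyloxy)phenyl]oxane-2,6-dione
Conditions: Ac2O, 120 °C, 2 h; evaporate; crystallise (toluene–heptane)
Reagents that add atoms: none
Why: Cyclodehydration of a glutaric acid through the mixed anhydride; the six-membered anhydride is achiral, with two enantiotopic carbonyl groups, and crystallisation removes residual diacid that would quench the Grignard reagent.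

Step 5
Reactants: 8 4-bromo-2-methoxyphenol
Product: 9 1-(benzyloxy)-4-bromo-2-methoxybenzene
Conditions: BnBr (1.1 equiv), K2CO3, acetone, reflux
Reagents that add atoms: benzyl bromide, BrCc1ccccc1
Why: Williamson etherification of a single phenol; the benzyl ether tolerates Grignard formation and is removed in step 7.

Step 6
Reactants: 9 1-(benzyloxy)-4-bromo-2-methoxybenzene (1.4 equiv); 7 4-[2,4,6-tris(benzyloxy)phenyl]oxane-2,6-dione (1.0 equiv)
Product: 11 (3R)-5-[4-(benzyloxy)-3-methoxyphenyl]-5-oxo-3-[2,4,6-tris(benzyloxy)phenyl]pentanoic acid, via aryl Grignard reagent 10 (not isolated)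
Conditions: Mg turnings, THF (minimum), 40 °C; dilute with toluene; sparteine (1.5 equiv, enantiomer giving the (3R) acid), 25 °C; add 7 in toluene, −78 °C, 16 h; 1 M HCl; recrystallise
Reagents that add atoms: none
Why: Nucleophilic acyl substitution: the diamine-bound arylmagnesium species coordinates and adds to one of the two enantiotopic carbonyl groups of 7, and the tetrahedral magnesium alkoxide collapses with opening of the anhydride to a keto carboxylate. The closest known reaction type is the sparteine-mediated desymmetrisation of 3-substituted glutaric anhydrides by aryl Grignard reagents to δ-keto acids. No ring is closed; the anhydride ring is opened and the C7–aryl bond is the only skeletal bond made. The prochiral carbon becomes stereogenic because its two CH2C(=O) arms now differ, and its configuration is set by reagent control, the chiral diamine on magnesium choosing between the two carbonyl groups. Two selectivities are needed, group selectivity and mono-addition. The first should be helped by the bulky 2,4,6-trisubstituted aryl group, which fixes the ring conformation and widens the difference between the two approaches. The second is secured by the magnesium carboxylate formed on ring opening, which is inert at −78 °C, and by the low electrophilicity of the new alkoxyaryl ketone. Toluene with a minimum of THF keeps the diamine on magnesium, and the crystalline acid offers a chance of enantiomeric enrichment.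

Step 7
Reactants: 11 (3R)-5-[4-(benzyloxy)-3-methoxyphenyl]-5-oxo-3-[2,4,6-tris(benzyloxy)phenyl]pentanoic acid
Product: 13 (4R)-5,7-dihydroxy-4-[2-(4-hydroxy-3-methoxyphenyl)ethyl]-3,4-dihydro-2H-chromen-2-one, via open-chain trihydroxyphenyl acid 12 (not isolated)
Conditions: H2 (4 bar), Pd/C (10 %), AcOH–EtOAc, 45 °C; filter; TsOH (cat.), toluene–THF, 70 °C
Reagents that add atoms: none
Why: Hydrogenolysis of the four benzyl ethers and of the electron-rich benzylic ketone (through the carbinol) to CH2, then acid-catalysed lactonisation; the two ortho hydroxyls are exchanged by aryl rotation, so one dihydrocoumarin should form, and no bond to the stereocentre is touched.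

Step 8
Reactants: 13 (4R)-5,7-dihydroxy-4-[2-(4-hydroxy-3-methoxyphenyl)ethyl]-3,4-dihydro-2H-chromen-2-one
Product: 14 (4R)-5,7-bis(benzyloxy)-4-{2-[4-(benzyloxy)-3-methoxyphenyl]ethyl}-3,4-dihydro-2H-chromen-2-one
Conditions: BnBr (3.3 equiv), K2CO3 (anhydrous), dry acetone, 50 °C
Reagents that add atoms: benzyl bromide, BrCc1ccccc1
Why: Williamson etherification of the three phenols under anhydrous conditions that should keep the aryl lactone closed, so the lactone oxygen is left as the only ring A oxygen without a benzyl group.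

Step 9
Reactants: 14 (4R)-5,7-bis(benzyloxy)-4-{2-[4-(benzyloxy)-3-methoxyphenyl]ethyl}-3,4-dihydro-2H-chromen-2-one
Product: 15 (3R)-3-[2,4-bis(benzyloxy)-6-hydroxyphenyl]-5-[4-(benzyloxy)-3-methoxyphenyl]-N-methoxy-N-methylpentanamide
Conditions: MeNH(OMe)·HCl (3 equiv), AlMe3 (3 equiv), CH2Cl2, 0 → 25 °C
Reagents that add atoms: N,O-dimethylhydroxylamine hydrochloride, CNOC.Cl
Why: Aluminium amide aminolysis of an aryl lactone to the Weinreb amide; the phenoxide is a good leaving group, so opening should be fast, and it frees exactly the oxygen that later becomes O1.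

Step 10
Reactants: 15 (3R)-3-[2,4-bis(benzyloxy)-6-hydroxyphenyl]-5-[4-(benzyloxy)-3-methoxyphenyl]-N-methoxy-N-methylpentanamide; 16 (2-phenylethyl)magnesium chloride (3 equiv)
Product: 17 (5R)-5-[2,4-bis(benzyloxy)-6-hydroxyphenyl]-7-[4-(benzyloxy)-3-methoxyphenyl]-1-phenylheptan-3-one
Conditions: THF, −20 → 0 °C; aq NH4Cl
Reagents that add atoms: none
Why: Grignard acylation through the chelated tetrahedral Weinreb intermediate stops at the ketone; one equivalent is consumed by the phenol, whose magnesium salt is too weak a nucleophile to re-close the lactone at this temperature.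

Step 11
Reactants: 17 (5R)-5-[2,4-bis(benzyloxy)-6-hydroxyphenyl]-7-[4-(benzyloxy)-3-methoxyphenyl]-1-phenylheptan-3-one
Product: 19 (5R)-5-[3-acetyl-4,6-bis(benzyloxy)-2-hydroxyphenyl]-7-[4-(benzyloxy)-3-methoxyphenyl]-1-phenylheptan-3-one, via aryl acetate 18 (not isolated)
Conditions: Ac2O, pyridine, DMAP (cat.), CH2Cl2, 25 °C; evaporate; TiCl4 (3 equiv), CH2Cl2, −20 → 0 °C; 1 M HCl
Reagents that add atoms: acetic anhydride, CC(=O)OC(C)=O
Why: O-acetylation followed by a Lewis-acid Fries rearrangement; the acetyl group should settle on the only free carbon ortho to the ester oxygen, where the product is held as a six-membered titanium chelate, while the para carbon is buried between two benzyloxy groups.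

Step 12
Reactants: 19 (5R)-5-[3-acetyl-4,6-bis(benzyloxy)-2-hydroxyphenyl]-7-[4-(benzyloxy)-3-methoxyphenyl]-1-phenylheptan-3-one
Product: 20 1-[4,6-bis(benzyloxy)-2-hydroxy-3-{(2R)-4-[4-(benzyloxy)-3-methoxyphenyl]-1-[2-(2-phenylethyl)-1,3-dioxolan-2-yl]butan-2-yl}phenyl]ethan-1-one
Conditions: HOCH2CH2OH (5 equiv), PPTS (0.2 equiv), toluene, reflux (Dean–Stark)
Reagents that add atoms: ethane-1,2-diol, OCCO
Why: Acid-catalysed ketalisation; the dialkyl ketone should react while the hydrogen-bonded, conjugated and doubly ortho-substituted aryl ketone does not, and PPTS is too weak to cleave benzyl ethers.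

Step 13
Reactants: 20 1-[4,6-bis(benzyloxy)-2-hydroxy-3-{(2R)-4-[4-(benzyloxy)-3-methoxyphenyl]-1-[2-(2-phenylethyl)-1,3-dioxolan-2-yl]butan-2-yl}phenyl]ethan-1-one; 21 benzaldehyde (1.5 equiv)
Product: 22 (2E)-1-[4,6-bis(benzyloxy)-2-hydroxy-3-{(2R)-4-[4-(benzyloxy)-3-methoxyphenyl]-1-[2-(2-phenylethyl)-1,3-dioxolan-2-yl]butan-2-yl}phenyl]-3-phenylprop-2-en-1-one
Conditions: KOH (50 % aq), EtOH, 25 °C, 24–48 h
Reagents that add atoms: none
Why: Claisen–Schmidt condensation through the enolate of the aryl methyl ketone, with E1cB dehydration to the (E)-enone; the only other enolisable ketone is masked as the dioxolane and the stereocentre has no acidic hydrogen.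

Step 14
Reactants: 22 (2E)-1-[4,6-bis(benzyloxy)-2-hydroxy-3-{(2R)-4-[4-(benzyloxy)-3-methoxyphenyl]-1-[2-(2-phenylethyl)-1,3-dioxolan-2-yl]butan-2-yl}phenyl]-3-phenylprop-2-en-1-one
Product: 23 5,7-bis(benzyloxy)-8-{(2R)-4-[4-(benzyloxy)-3-methoxyphenyl]-1-[2-(2-phenylethyl)-1,3-dioxolan-2-yl]butan-2-yl}-3-hydroxy-2-phenyl-4H-chromen-4-one
Conditions: H2O2 (30 %, 5 equiv), NaOH (2 M aq), MeOH–THF, 0 → 25 °C
Reagents that add atoms: hydrogen peroxide, OO
Why: Algar–Flynn–Oyamada oxidative cyclisation; the single free phenoxide, on the carbon next to the chain-bearing carbon, closes 6-endo onto the β-carbon while the α-carbon is hydroxylated, and further oxidation gives the flavonol with the chain necessarily at C8.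

Step 15
Reactants: 23 5,7-bis(benzyloxy)-8-{(2R)-4-[4-(benzyloxy)-3-methoxyphenyl]-1-[2-(2-phenylethyl)-1,3-dioxolan-2-yl]butan-2-yl}-3-hydroxy-2-phenyl-4H-chromen-4-one
Product: 25 3,5,7-trihydroxy-8-[(3R)-1-(4-hydroxy-3-methoxyphenyl)-5-oxo-7-phenylheptan-3-yl]-2-phenyl-4H-chromen-4-one, via tribenzyl flavonol ketone 24 (not isolated)
Conditions: HCl (0.5 M aq, cat.), THF, 40 °C; then Pd/C (10 %), H2 (1 bar), THF–EtOAc, 25 °C
Reagents that add atoms: water, O
Why: Acid hydrolysis of the dioxolane followed by hydrogenolysis of the three benzyl ethers; the tetrasubstituted C2=C3 bond, the dialkyl ketone and the methyl ether should not react at 1 bar, and the stereocentre is not involved.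

## Compound list

1 | 2,4,6-trihydroxybenzaldehyde | O=Cc1c(O)cc(O)cc1O | starting material
2 | 2,4,6-tris(benzyloxy)benzaldehyde | O=Cc1c(OCc2ccccc2)cc(OCc2ccccc2)cc1OCc1ccccc1 | intermediate
3 | ethyl acetoacetate | CCOC(=O)CC(C)=O | starting material
4 | ethyl 3-oxo-2-{[2,4,6-tris(benzyloxy)phenyl]methylidene}butanoate (E/Z not defined) | CCOC(=O)C(=Cc1c(OCc2ccccc2)cc(OCc2ccccc2)cc1OCc1ccccc1)C(C)=O | intermediate
5 | diethyl 2,4-diacetyl-3-[2,4,6-tris(benzyloxy)phenyl]pentanedioate (diastereomer mixture) | CCOC(=O)C(C(C)=O)C(C(C(C)=O)C(=O)OCC)c1c(OCc2ccccc2)cc(OCc2ccccc2)cc1OCc1ccccc1 | intermediate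
6 | 3-[2,4,6-tris(benzyloxy)phenyl]pentanedioic acid | OC(=O)CC(CC(=O)O)c1c(OCc2ccccc2)cc(OCc2ccccc2)cc1OCc1ccccc1 | intermediate
7 | 4-[2,4,6-tris(benzyloxy)phenyl]oxane-2,6-dione | O=C1CC(CC(=O)O1)c1c(OCc2ccccc2)cc(OCc2ccccc2)cc1OCc1ccccc1 | intermediate
8 | 4-bromo-2-methoxyphenol | COc1cc(Br)ccc1O | starting material
9 | 1-(benzyloxy)-4-bromo-2-methoxybenzene | COc1cc(Br)ccc1OCc1ccccc1 | intermediate
10 | [4-(benzyloxy)-3-methoxyphenyl]magnesium bromide | COc1cc([Mg]Br)ccc1OCc1ccccc1 | intermediate
11 | (3R)-5-[4-(benzyloxy)-3-methoxyphenyl]-5-oxo-3-[2,4,6-tris(benzyloxy)phenyl]pentanoic acid | OC(=O)C[C@@H](CC(=O)c1ccc(OCc2ccccc2)c(OC)c1)c1c(OCc2ccccc2)cc(OCc2ccccc2)cc1OCc1ccccc1 | intermediate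
12 | (3R)-5-(4-hydroxy-3-methoxyphenyl)-3-(2,4,6-trihydroxyphenyl)pentanoic acid | OC(=O)C[C@@H](CCc1ccc(O)c(OC)c1)c1c(O)cc(O)cc1O | intermediate
13 | (4R)-5,7-dihydroxy-4-[2-(4-hydroxy-3-methoxyphenyl)ethyl]-3,4-dihydro-2H-chromen-2-one | O=C1C[C@@H](CCc2ccc(O)c(OC)c2)c2c(O)cc(O)cc2O1 | intermediate
14 | (4R)-5,7-bis(benzyloxy)-4-{2-[4-(benzyloxy)-3-methoxyphenyl]ethyl}-3,4-dihydro-2H-chromen-2-one | O=C1C[C@@H](CCc2ccc(OCc3ccccc3)c(OC)c2)c2c(OCc3ccccc3)cc(OCc3ccccc3)cc2O1 | intermediate
15 | (3R)-3-[2,4-bis(benzyloxy)-6-hydroxyphenyl]-5-[4-(benzyloxy)-3-methoxyphenyl]-N-methoxy-N-methylpentanamide | CON(C)C(=O)C[C@@H](CCc1ccc(OCc2ccccc2)c(OC)c1)c1c(O)cc(OCc2ccccc2)cc1OCc1ccccc1 | intermediate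
16 | (2-phenylethyl)magnesium chloride | Cl[Mg]CCc1ccccc1 | starting material
17 | (5R)-5-[2,4-bis(benzyloxy)-6-hydroxyphenyl]-7-[4-(benzyloxy)-3-methoxyphenyl]-1-phenylheptan-3-one | O=C(CCc1ccccc1)C[C@@H](CCc1ccc(OCc2ccccc2)c(OC)c1)c1c(O)cc(OCc2ccccc2)cc1OCc1ccccc1 | intermediate
18 | 3,5-bis(benzyloxy)-2-[(3R)-1-[4-(benzyloxy)-3-methoxyphenyl]-5-oxo-7-phenylheptan-3-yl]phenyl acetate | O=C(CCc1ccccc1)C[C@@H](CCc1ccc(OCc2ccccc2)c(OC)c1)c1c(OC(C)=O)cc(OCc2ccccc2)cc1OCc1ccccc1 | intermediate
19 | (5R)-5-[3-acetyl-4,6-bis(benzyloxy)-2-hydroxyphenyl]-7-[4-(benzyloxy)-3-methoxyphenyl]-1-phenylheptan-3-one | O=C(CCc1ccccc1)C[C@@H](CCc1ccc(OCc2ccccc2)c(OC)c1)c1c(O)c(C(C)=O)c(OCc2ccccc2)cc1OCc1ccccc1 | intermediate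
20 | 1-[4,6-bis(benzyloxy)-2-hydroxy-3-{(2R)-4-[4-(benzyloxy)-3-methoxyphenyl]-1-[2-(2-phenylethyl)-1,3-dioxolan-2-yl]butan-2-yl}phenyl]ethan-1-one | CC(=O)c1c(O)c([C@H](CCc2ccc(OCc3ccccc3)c(OC)c2)CC2(CCc3ccccc3)OCCO2)c(OCc2ccccc2)cc1OCc1ccccc1 | intermediate
21 | benzaldehyde | O=Cc1ccccc1 | starting material
22 | (2E)-1-[4,6-bis(benzyloxy)-2-hydroxy-3-{(2R)-4-[4-(benzyloxy)-3-methoxyphenyl]-1-[2-(2-phenylethyl)-1,3-dioxolan-2-yl]butan-2-yl}phenyl]-3-phenylprop-2-en-1-one | O=C(/C=C/c1ccccc1)c1c(O)c([C@H](CCc2ccc(OCc3ccccc3)c(OC)c2)CC2(CCc3ccccc3)OCCO2)c(OCc2ccccc2)cc1OCc1ccccc1 | intermediate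
23 | 5,7-bis(benzyloxy)-8-{(2R)-4-[4-(benzyloxy)-3-methoxyphenyl]-1-[2-(2-phenylethyl)-1,3-dioxolan-2-yl]butan-2-yl}-3-hydroxy-2-phenyl-4H-chromen-4-one | COc1cc(CC[C@H](CC2(CCc3ccccc3)OCCO2)c2c(OCc3ccccc3)cc(OCc3ccccc3)c3c(=O)c(O)c(-c4ccccc4)oc23)ccc1OCc1ccccc1 | intermediate
24 | 5,7-bis(benzyloxy)-8-[(3R)-1-[4-(benzyloxy)-3-methoxyphenyl]-5-oxo-7-phenylheptan-3-yl]-3-hydroxy-2-phenyl-4H-chromen-4-one | COc1cc(CC[C@H](CC(=O)CCc2ccccc2)c2c(OCc3ccccc3)cc(OCc3ccccc3)c3c(=O)c(O)c(-c4ccccc4)oc23)ccc1OCc1ccccc1 | intermediate
25 | 3,5,7-trihydroxy-8-[(3R)-1-(4-hydroxy-3-methoxyphenyl)-5-oxo-7-phenylheptan-3-yl]-2-phenyl-4H-chromen-4-one | COc1cc(CC[C@H](CC(=O)CCc2ccccc2)c2c(O)cc(O)c3c(=O)c(O)c(-c4ccccc4)oc23)ccc1O | target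

## Step count and least certain steps

Total step count: 15. Longest linear sequence: 14 steps (steps 1–4 and 6–15, from 1 to 25); step 5 is a one-step branch to 9.

Step 6 (key step). The most likely failure is insufficient discrimination between the two enantiotopic carbonyl groups, because the very bulky aryl group and residual THF may loosen the fit between the diamine–magnesium complex and the anhydride. Slow addition at −78 °C is the second concern. Fallback: from 7, desymmetrising methanolysis with a dimeric cinchona alkaloid organocatalyst (the pseudo-enantiomer that delivers the (R) hemiester) would give (3R)-5-methoxy-5-oxo-3-[2,4,6-tris(benzyloxy)phenyl]pentanoic acid F1. Oxalyl chloride would convert it into methyl (3S)-5-chloro-5-oxo-3-[2,4,6-tris(benzyloxy)phenyl]pentanoate F2 (the descriptor changes by priority only). Negishi acylation with the arylzinc chloride made from 10 and ZnCl2, catalysed by Pd(PPh3)4, would give methyl (3R)-5-[4-(benzyloxy)-3-methoxyphenyl]-5-oxo-3-[2,4,6-tris(benzyloxy)phenyl]pentanoate F3, and LiOH in aqueous THF would return the route to 11.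

Step 11. The acetyl group may migrate to the para carbon, or the Lewis acid may remove the benzyl group that flanks the new ketone. Either would destroy the pattern of one free ortho-hydroxy ketone. Fallback: from 17, ketalisation first (ethane-1,2-diol, PPTS) would give 3,5-bis(benzyloxy)-2-{(2R)-4-[4-(benzyloxy)-3-methoxyphenyl]-1-[2-(2-phenylethyl)-1,3-dioxolan-2-yl]butan-2-yl}phenol F4. Magnesium-mediated ortho-formylation (MgCl2, Et3N, paraformaldehyde), which takes place only next to a free hydroxyl, would give 4,6-bis(benzyloxy)-2-hydroxy-3-{(2R)-4-[4-(benzyloxy)-3-methoxyphenyl]-1-[2-(2-phenylethyl)-1,3-dioxolan-2-yl]butan-2-yl}benzaldehyde F5. MeMgBr would give 3,5-bis(benzyloxy)-2-{(2R)-4-[4-(benzyloxy)-3-methoxyphenyl]-1-[2-(2-phenylethyl)-1,3-dioxolan-2-yl]butan-2-yl}-6-(1-hydroxyethyl)phenol F6, and MnO2 would oxidise it to 20, where the route is rejoined.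

Step 14. The oxidation may be diverted to the aurone by five-membered closure of the phenoxide onto the α-carbon of the epoxide, a path that a 6'-alkoxy group favours by twisting the enone out of the ring plane. Fallback: from 20, the dianion formed with LiN(SiMe3)2 would be C-benzoylated by benzoyl chloride (a Baker–Venkataraman-type acyl transfer) to 1-[4,6-bis(benzyloxy)-2-hydroxy-3-{(2R)-4-[4-(benzyloxy)-3-methoxyphenyl]-1-[2-(2-phenylethyl)-1,3-dioxolan-2-yl]butan-2-yl}phenyl]-3-phenylpropane-1,3-dione F7. TsOH in wet toluene would close the pyranone and hydrolyse the dioxolane to 5,7-bis(benzyloxy)-8-[(3R)-1-[4-(benzyloxy)-3-methoxyphenyl]-5-oxo-7-phenylheptan-3-yl]-2-phenyl-4H-chromen-4-one F8. Epoxidation of the C2=C3 bond with dimethyldioxirane and acid-induced opening would give 24, which the hydrogenolysis of step 15 converts into 25.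

Step 8. The aryl lactone may be opened by adventitious hydroxide or by a phenoxide during the basic alkylation, and the freed oxygen then benzylated, which would erase the difference between the ring A oxygens. Fallback: from 11, ionic hydrogenation (Et3SiH, CF3CO2H) would remove the C7 oxygen with all benzyl ethers in place to give (3R)-5-[4-(benzyloxy)-3-methoxyphenyl]-3-[2,4,6-tris(benzyloxy)phenyl]pentanoic acid F9. Oxalyl chloride would give (3R)-5-[4-(benzyloxy)-3-methoxyphenyl]-3-[2,4,6-tris(benzyloxy)phenyl]pentanoyl chloride F10. On gentle warming with catalytic ZnCl2 an ortho benzyloxy oxygen attacks the acyl carbon, and loss of benzyl chloride from the oxonium ion would deliver 14 directly, bypassing steps 7 and 8.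

Step 7. Removal of the C7 oxygen may be incomplete: after debenzylation the ortho hydroxyl or the acid can capture the benzylic carbinol or cation at C7 as a cyclic ether or lactone that is hydrogenolysed only slowly, and forcing it with strong acid would endanger the stereocentre by retro-Michael cleavage. Fallback: from 11, NaBH4 would reduce the ketone and acidification would close (4R)-6-[4-(benzyloxy)-3-methoxyphenyl]-4-[2,4,6-tris(benzyloxy)phenyl]oxan-2-one F11 (both C6 epimers). Neutral hydrogenolysis (Pd/C, H2, EtOAc) would cleave the benzylic lactone C–O bond together with the benzyl ethers to give 12, which lactonises to 13 as in step 7.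

Step 2. The second (Michael) addition may stall at the hindered, electron-rich arylidene, or the Knoevenagel step may revert. Fallback: from 2, Knoevenagel condensation with diethyl malonate under TiCl4 and pyridine would give diethyl 2-{[2,4,6-tris(benzyloxy)phenyl]methylidene}propanedioate F12. Irreversible conjugate addition of the lithium enolate of ethyl acetate (LiN(iPr)2, THF, −78 °C) would give triethyl 2-[2,4,6-tris(benzyloxy)phenyl]propane-1,1,3-tricarboxylate F13. KOH hydrolysis, acidification and thermal decarboxylation would give 6.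

## Further compounds

F1 | step 6 | (3R)-5-methoxy-5-oxo-3-[2,4,6-tris(benzyloxy)phenyl]pentanoic acid | COC(=O)C[C@@H](CC(=O)O)c1c(OCc2ccccc2)cc(OCc2ccccc2)cc1OCc1ccccc1
F2 | step 6 | methyl (3S)-5-chloro-5-oxo-3-[2,4,6-tris(benzyloxy)phenyl]pentanoate | COC(=O)C[C@@H](CC(Cl)=O)c1c(OCc2ccccc2)cc(OCc2ccccc2)cc1OCc1ccccc1
F3 | step 6 | methyl (3R)-5-[4-(benzyloxy)-3-methoxyphenyl]-5-oxo-3-[2,4,6-tris(benzyloxy)phenyl]pentanoate | COC(=O)C[C@@H](CC(=O)c1ccc(OCc2ccccc2)c(OC)c1)c1c(OCc2ccccc2)cc(OCc2ccccc2)cc1OCc1ccccc1
F4 | step 11 | 3,5-bis(benzyloxy)-2-{(2R)-4-[4-(benzyloxy)-3-methoxyphenyl]-1-[2-(2-phenylethyl)-1,3-dioxolan-2-yl]butan-2-yl}phenol | Oc1cc(OCc2ccccc2)cc(OCc2ccccc2)c1[C@H](CCc1ccc(OCc2ccccc2)c(OC)c1)CC1(CCc2ccccc2)OCCO1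
F5 | step 11 | 4,6-bis(benzyloxy)-2-hydroxy-3-{(2R)-4-[4-(benzyloxy)-3-methoxyphenyl]-1-[2-(2-phenylethyl)-1,3-dioxolan-2-yl]butan-2-yl}benzaldehyde | O=Cc1c(O)c([C@H](CCc2ccc(OCc3ccccc3)c(OC)c2)CC2(CCc3ccccc3)OCCO2)c(OCc2ccccc2)cc1OCc1ccccc1
F6 | step 11 | 3,5-bis(benzyloxy)-2-{(2R)-4-[4-(benzyloxy)-3-methoxyphenyl]-1-[2-(2-phenylethyl)-1,3-dioxolan-2-yl]butan-2-yl}-6-(1-hydroxyethyl)phenol (both carbinol epimers) | CC(O)c1c(O)c([C@H](CCc2ccc(OCc3ccccc3)c(OC)c2)CC2(CCc3ccccc3)OCCO2)c(OCc2ccccc2)cc1OCc1ccccc1
F7 | step 14 | 1-[4,6-bis(benzyloxy)-2-hydroxy-3-{(2R)-4-[4-(benzyloxy)-3-methoxyphenyl]-1-[2-(2-phenylethyl)-1,3-dioxolan-2-yl]butan-2-yl}phenyl]-3-phenylpropane-1,3-dione | O=C(CC(=O)c1ccccc1)c1c(O)c([C@H](CCc2ccc(OCc3ccccc3)c(OC)c2)CC2(CCc3ccccc3)OCCO2)c(OCc2ccccc2)cc1OCc1ccccc1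
F8 | step 14 | 5,7-bis(benzyloxy)-8-[(3R)-1-[4-(benzyloxy)-3-methoxyphenyl]-5-oxo-7-phenylheptan-3-yl]-2-phenyl-4H-chromen-4-one | COc1cc(CC[C@H](CC(=O)CCc2ccccc2)c2c(OCc3ccccc3)cc(OCc3ccccc3)c3c(=O)cc(-c4ccccc4)oc23)ccc1OCc1ccccc1
F9 | step 8 | (3R)-5-[4-(benzyloxy)-3-methoxyphenyl]-3-[2,4,6-tris(benzyloxy)phenyl]pentanoic acid | OC(=O)C[C@@H](CCc1ccc(OCc2ccccc2)c(OC)c1)c1c(OCc2ccccc2)cc(OCc2ccccc2)cc1OCc1ccccc1
F10 | step 8 | (3R)-5-[4-(benzyloxy)-3-methoxyphenyl]-3-[2,4,6-tris(benzyloxy)phenyl]pentanoyl chloride | ClC(=O)C[C@@H](CCc1ccc(OCc2ccccc2)c(OC)c1)c1c(OCc2ccccc2)cc(OCc2ccccc2)cc1OCc1ccccc1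
F11 | step 7 | (4R)-6-[4-(benzyloxy)-3-methoxyphenyl]-4-[2,4,6-tris(benzyloxy)phenyl]oxan-2-one (both C6 epimers) | O=C1C[C@@H](CC(O1)c1ccc(OCc2ccccc2)c(OC)c1)c1c(OCc2ccccc2)cc(OCc2ccccc2)cc1OCc1ccccc1
F12 | step 2 | diethyl 2-{[2,4,6-tris(benzyloxy)phenyl]methylidene}propanedioate | CCOC(=O)C(=Cc1c(OCc2ccccc2)cc(OCc2ccccc2)cc1OCc1ccccc1)C(=O)OCC
F13 | step 2 | triethyl 2-[2,4,6-tris(benzyloxy)phenyl]propane-1,1,3-tricarboxylate (racemic) | CCOC(=O)CC(C(C(=O)OCC)C(=O)OCC)c1c(OCc2ccccc2)cc(OCc2ccccc2)cc1OCc1ccccc1
A1 | alternative 1 | 2-{(2R)-4-[4-(benzyloxy)-3-methoxyphenyl]-1-[2-(2-phenylethyl)-1,3-dioxolan-2-yl]butan-2-yl}-5-ethoxy-3-[(triisopropylsilyl)oxy]phenol | CCOc1cc(O)c([C@H](CCc2ccc(OCc3ccccc3)c(OC)c2)CC2(CCc3ccccc3)OCCO2)c(O[Si](C(C)C)(C(C)C)C(C)C)c1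
A2 | alternative 1 | triisopropyl{[(3R)-5-[4-(benzyloxy)-3-methoxyphenyl]-3-{[2-(2-phenylethyl)-1,3-dioxolan-2-yl]methyl}pent-1-yn-1-yl]oxy}silane | CC(C)[Si](C(C)C)(C(C)C)OC#C[C@H](CCc1ccc(OCc2ccccc2)c(OC)c1)CC1(CCc2ccccc2)OCCO1
A3 | alternative 1 | 3-ethoxycyclobut-2-en-1-one | CCOC1=CC(=O)C1
A4 | alternative 2 | 3,5,7-tris(benzyloxy)-8-[(1E,3S)-1-[4-(benzyloxy)-3-methoxyphenyl]-5-oxo-7-phenylhept-1-en-3-yl]-2-phenyl-4H-chromen-4-one | O=C(CCc1ccccc1)C[C@@H](/C=C/c1ccc(OCc2ccccc2)c(OC)c1)c1c(OCc2ccccc2)cc(OCc2ccccc2)c2c(=O)c(OCc3ccccc3)c(-c3ccccc3)oc12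
A5 | alternative 2 | (1R,2E)-1-[4-(benzyloxy)-3-methoxyphenyl]-3-[3,5,7-tris(benzyloxy)-4-oxo-2-phenyl-4H-chromen-8-yl]prop-2-en-1-yl 3-oxo-5-phenylpentanoate | O=C(CCc1ccccc1)CC(=O)O[C@@H](c1ccc(OCc2ccccc2)c(OC)c1)/C=C/c1c(OCc2ccccc2)cc(OCc2ccccc2)c2c(=O)c(OCc3ccccc3)c(-c3ccccc3)oc12
A6 | alternative 3 | 1-{2,4,6-trihydroxy-3-[(2R)-4-[4-(benzyloxy)-3-methoxyphenyl]-1-[2-(2-phenylethyl)-1,3-dioxolan-2-yl]butan-2-yl]phenyl}ethan-1-one | CC(=O)c1c(O)cc(O)c([C@H](CCc2ccc(OCc3ccccc3)c(OC)c2)CC2(CCc3ccccc3)OCCO2)c1O
A7 | alternative 3 | 4-hydroxy-5-{(2R)-4-[4-(benzyloxy)-3-methoxyphenyl]-1-[2-(2-phenylethyl)-1,3-dioxolan-2-yl]butan-2-yl}-6-(2-oxopropyl)-2H-pyran-2-one | CC(=O)CC1=C([C@H](CCc2ccc(OCc3ccccc3)c(OC)c2)CC2(CCc3ccccc3)OCCO2)C(O)=CC(=O)O1
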